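The ten-membered carbocycle (C1 ketone, C2, C3, C4 carbinol, C5, C6 acyloxy, C7/C8 lactone fusion, C9, C10 CHMe) is disconnected at C2–C3. Because this bond lies between the C1 carbonyl and the C4 tertiary carbinol, it is the retron of a cyclic 2-ene-1,4-diol: ring-closing metathesis of two vinyl carbinols closes the ring in one operation, and hydrogenation plus oxidation at C1 finish it. The precursor is an acyclic diene carrying the cis-fused lactone (its methylene masked as a dimethylamine adduct), the C6 isobutyrate, a C1 vinyl carbinol and the C4 vinyl carbinol of (R)-linalool; C8 is bought, C10, C7 and C6 are relayed from it.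

Key step: step 16

Remark on the chemistry: locants follow the target skeleton throughout (C11 = lactone α-carbon, C12 = lactone carbonyl, C13 = exocyclic methylene, C14 = methyl on C4, C15 = methyl on C10). (S)-5-[(Trityloxy)methyl]dihydrofuran-2(3H)-one (derived from L-glutamic acid) and (R)-(−)-linalool are assumed to be commercial in high enantiomeric purity.

**Fragment with C7–C10, C1, C2 (steps 1–7)**

Step 1
Reactants: 1 (S)-5-[(trityloxy)methyl]dihydrofuran-2(3H)-one
Product: 2 (3R,5S)-3-methyl-5-[(trityloxy)methyl]dihydrofuran-2(3H)-one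
Conditions: LiN(i-Pr)2 (LDA), THF, −78 °C; MeI, −78 °C
Reagents that add atoms: iodomethane, CI
Why: Alkylation of the lactone lithium enolate; MeI should approach anti to the bulky CH2OTr group at C8, giving the trans lactone and so the (R) methyl center C10.

Step 2
Reactants: 2 (3R,5S)-3-methyl-5-[(trityloxy)methyl]dihydrofuran-2(3H)-one
Product: 4 (4R,6S)-4-methyl-7-(trityloxy)hept-1-ene-3,6-diol (C3 epimers), via lactol 3 (not isolated)
Conditions: i-Bu2AlH, CH2Cl2, −78 °C; then CH2=CHMgBr (excess), THF, −78 → 0 °C; aq. potassium sodium tartrate work-up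
Reagents that add atoms: vinylmagnesium bromide, C=C[Mg]Br
Why: One-pot partial reduction of the lactone to its aluminium lactolate and Grignard addition to the ring-opened hydroxy aldehyde; the new C1 carbinol forms as an epimer mixture that converges in step 18.

Step 3
Reactants: 4 (4R,6S)-4-methyl-7-(trityloxy)hept-1-ene-3,6-diol
Product: 5 (4R,6S)-3,6-bis[(4-methoxybenzyl)oxy]-4-methyl-7-(trityloxy)hept-1-ene
Conditions: NaH, 4-MeOC6H4CH2Cl, Bu4NI (cat.), DMF, 0 °C → rt
Reagents that add atoms: 4-methoxybenzyl chloride, COc1ccc(CCl)cc1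
Why: Williamson etherification of both secondary hydroxyls; the PMB ether is a small, coordinating group at O8 (needed in step 12) and is removed oxidatively without strong acid.

Step 4
Reactants: 5 (4R,6S)-3,6-bis[(4-methoxybenzyl)oxy]-4-methyl-7-(trityloxy)hept-1-ene
Product: 6 (2S,4R)-2,5-bis[(4-methoxybenzyl)oxy]-4-methylhept-6-en-1-ol
Conditions: CSA (cat.), MeOH/CH2Cl2 (1:1), 0 °C
Reagents that add atoms: none
Why: Acid-catalysed methanolysis of the trityl ether through the trityl cation, which should leave the PMB ethers untouched.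

Step 5
Reactants: 6 (2S,4R)-2,5-bis[(4-methoxybenzyl)oxy]-4-methylhept-6-en-1-ol
Product: 7 (2S,4R)-2,5-bis[(4-methoxybenzyl)oxy]-4-methylhept-6-enal
Conditions: Dess–Martin periodinane, NaHCO3, CH2Cl2, 0 °C → rt
Reagents that add atoms: none
Why: Dess–Martin oxidation under buffered neutral conditions, which should not epimerise the α-alkoxy center C8.

Step 6
Reactants: 7 (2S,4R)-2,5-bis[(4-methoxybenzyl)oxy]-4-methylhept-6-enal; 8 methyl acrylate
Product: 9 methyl (4S,6R)-3-hydroxy-4,7-bis[(4-methoxybenzyl)oxy]-6-methyl-2-methylidenenon-8-enoate (C3 epimers)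
Conditions: DABCO (1 equiv), neat 8 (excess), rt
Reagents that add atoms: none
Why: Morita–Baylis–Hillman reaction of an activated α-alkoxy aldehyde; the new carbinol center (C7) is erased in step 7.

Step 7
Reactants: 9 methyl (4S,6R)-3-hydroxy-4,7-bis[(4-methoxybenzyl)oxy]-6-methyl-2-methylidenenon-8-enoate
Product: 10 methyl (2Z,4S,6R)-2-(bromomethyl)-4,7-bis[(4-methoxybenzyl)oxy]-6-methylnona-2,8-dienoate
Conditions: NBS, Me2S, CH2Cl2, 0 °C → rt
Reagents that add atoms: N-bromosuccinimide, O=C1CCC(=O)N1Br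
Why: Corey–Kim-type activation of the allylic alcohol as an alkoxysulfonium ion and SN2' attack of bromide, which should give the more stable (Z)-enoate with C8 trans to the ester.

**Fragment with C3–C6, C14 (steps 8–11)**

Step 8
Reactants: 11 (R)-(−)-linalool
Product: 12 (R)-triethyl[(3,7-dimethylocta-1,6-dien-3-yl)oxy]silane
Conditions: Et3SiOTf, 2,6-lutidine, CH2Cl2, −78 → 0 °C
Reagents that add atoms: triethylsilyl trifluoromethanesulfonate, CC[Si](CC)(CC)OS(=O)(=O)C(F)(F)F
Why: Silylation of the tertiary alcohol with a silyl triflate; the C4 center with its methyl and vinyl groups is bought.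

Step 9
Reactants: 12 (R)-triethyl[(3,7-dimethylocta-1,6-dien-3-yl)oxy]silane
Product: 13 (R)-4-methyl-4-[(triethylsilyl)oxy]hex-5-enal
Conditions: O3, CH2Cl2, −78 °C (Sudan Red 7B indicator); then PPh3, −78 °C → rt
Reagents that add atoms: ozone, [O-][O+]=O
Why: Chemoselective ozonolysis; the electron-rich trisubstituted olefin should react well before the monosubstituted vinyl group.

Step 10
Reactants: 13 (R)-4-methyl-4-[(triethylsilyl)oxy]hex-5-enal
Product: 14 triethyl{[(3R)-3-methyl-6-[(trimethylsilyl)oxy]hexa-1,5-dien-3-yl]oxy}silane (E/Z mixture)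
Conditions: Me3SiOTf, Et3N, CH2Cl2, 0 °C → rt
Reagents that add atoms: trimethylsilyl trifluoromethanesulfonate, C[Si](C)(C)OS(=O)(=O)C(F)(F)F
Why: Soft enolisation of the aldehyde to its silyl enol ether, which prepares the one-carbon degradation.

Step 11
Reactants: 14 triethyl{[(3R)-3-methyl-6-[(trimethylsilyl)oxy]hexa-1,5-dien-3-yl]oxy}silane
Product: 15 (R)-3-methyl-3-[(triethylsilyl)oxy]pent-4-enal
Conditions: O3, CH2Cl2, −78 °C (stopped at the indicator end point); then PPh3
Reagents that add atoms: ozone, [O-][O+]=O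
Why: Ozonolysis of the enol ether, far more reactive than the vinyl group, excises one carbon as a formate and gives the C6 aldehyde.

**Union and endgame (steps 12–19)**

Step 12
Reactants: 10 methyl (2Z,4S,6R)-2-(bromomethyl)-4,7-bis[(4-methoxybenzyl)oxy]-6-methylnona-2,8-dienoate; 15 (R)-3-methyl-3-[(triethylsilyl)oxy]pent-4-enal
Product: 16 methyl 2-[(3R,5R,6R,7S,9R)-5-hydroxy-7,10-bis[(4-methoxybenzyl)oxy]-3,9-dimethyl-3-[(triethylsilyl)oxy]dodeca-1,11-dien-6-yl]prop-2-enoate (C10 epimers)
Conditions: In powder, THF/H2O (3:1), rt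
Reagents that add atoms: none
Why: Indium-mediated Barbier 2-(alkoxycarbonyl)allylation in which the allylindium from 10 attacks 15 through its γ-carbon C7 in a six-membered chair transition state, the (Z)-configured reagent giving the syn C6/C7 relationship, while C8 controls the face of C7 (C8–H eclipses the C7=C11 bond to avoid allylic 1,3-strain and the C8 ether oxygen holds indium, so the aldehyde is delivered syn to O8 and anti to C9), setting C7 and C6 in one event.

Step 13
Reactants: 16 methyl 2-[(3R,5R,6R,7S,9R)-5-hydroxy-7,10-bis[(4-methoxybenzyl)oxy]-3,9-dimethyl-3-[(triethylsilyl)oxy]dodeca-1,11-dien-6-yl]prop-2-enoate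
Product: 17 methyl 2-[(3R,5R,6S,7S,9R)-7,10-bis[(4-methoxybenzyl)oxy]-3,9-dimethyl-5-[(2-methylpropanoyl)oxy]-3-[(triethylsilyl)oxy]dodeca-1,11-dien-6-yl]prop-2-enoate
Conditions: (i-PrCO)2O, DMAP, Et3N, CH2Cl2, 0 °C → rt
Reagents that add atoms: isobutyric anhydride, CC(C)C(=O)OC(=O)C(C)C
Why: DMAP-catalysed acylation of the only free hydroxyl (O6) with retention, which installs the isobutyrate and prevents O6 from closing a lactone later.

Step 14
Reactants: 17 methyl 2-[(3R,5R,6S,7S,9R)-7,10-bis[(4-methoxybenzyl)oxy]-3,9-dimethyl-5-[(2-methylpropanoyl)oxy]-3-[(triethylsilyl)oxy]dodeca-1,11-dien-6-yl]prop-2-enoate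
Product: 19 (1R,3R)-3-hydroxy-1-[(2S,3S)-2-[(2R)-3-hydroxy-2-methylpent-4-en-1-yl]-4-methylidene-5-oxooxolan-3-yl]-3-methylpent-4-en-1-yl 2-methylpropanoate (carbinol epimers at C1), via dihydroxy ester 18 (not isolated)
Conditions: DDQ, CH2Cl2/pH 7 buffer (10:1), 0 °C → rt; filtration, concentration; then PPTS, MeOH, 40 °C
Reagents that add atoms: none
Why: Oxidative PMB ether cleavage frees O8 and O1, then mild acid removes the silyl ether and closes the γ-lactone from O8 onto the acrylate ester (O6 is acylated, so only this lactone can form); no stereocenter is touched and the cis fusion follows from the C7/C8 configuration set in step 12.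

Step 15
Reactants: 19 (1R,3R)-3-hydroxy-1-[(2S,3S)-2-[(2R)-3-hydroxy-2-methylpent-4-en-1-yl]-4-methylidene-5-oxooxolan-3-yl]-3-methylpent-4-en-1-yl 2-methylpropanoate
Product: 20 (1R,3R)-1-[(2S,3S)-4-[(dimethylamino)methyl]-2-[(2R)-3-hydroxy-2-methylpent-4-en-1-yl]-5-oxooxolan-3-yl]-3-hydroxy-3-methylpent-4-en-1-yl 2-methylpropanoate (epimers at C1 and C11)
Conditions: Me2NH (2 M in THF), MeOH, 0 °C → rt
Reagents that add atoms: dimethylamine, CNC
Why: Aza-Michael addition masks the α-methylene lactone, whose olefin would otherwise close a six-membered ring with the C4 vinyl group in step 16 and be reduced in step 17; the new C11 center is removed in step 19.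

Step 16
Reactants: 20 (1R,3R)-1-[(2S,3S)-4-[(dimethylamino)methyl]-2-[(2R)-3-hydroxy-2-methylpent-4-en-1-yl]-5-oxooxolan-3-yl]-3-hydroxy-3-methylpent-4-en-1-yl 2-methylpropanoate
Product: 21 (3aS,4R,6R,10R,11aS)-3-[(dimethylamino)methyl]-6,9-dihydroxy-6,10-dimethyl-2-oxo-2,3,3a,4,5,6,9,10,11,11a-decahydrocyclodeca[b]furan-4-yl 2-methylpropanoate (epimers at C9 and C3 of the bicycle)
Conditions: CSA (1.0 equiv); second-generation Grubbs catalyst [RuCl2(=CHPh)(H2IMes)(PCy3)] (10 mol %), 1,4-benzoquinone (20 mol %), CH2Cl2 (1 mM), 40 °C; aq. NaHCO3 work-up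
Reagents that add atoms: none
Why: The ruthenium benzylidene exchanges with the less hindered C1 vinyl group, and the new alkylidene engages the C4 vinyl group through a ruthenacyclobutane, releasing ethylene and forming C2=C3; the closest known reaction type is ring-closing metathesis of densely oxygenated dienes with allylic hydroxyl or ether groups to ten-membered carbocycles. One ring is closed, the ten-membered carbocycle C1–C10, by macrocyclic ring-closing metathesis that fuses it to the preformed lactone. No stereocenter is created: the C2=C3 geometry (Z expected) is erased in step 17 and both C1 epimers converge on the ketone in step 18. The step needs cyclisation to win over acyclic diene metathesis and needs the catalyst to meet only the two vinyl groups: high dilution, the cis-fused lactone and the five substituted ring atoms (C4, C6, C7, C8, C10, with quaternary C4 as a gem-dialkyl turn) should fold the chain, and the aminomethyl mask removes the competing lactone olefin. Protonation of the amine by CSA keeps nitrogen off ruthenium, and benzoquinone suppresses ruthenium hydride isomerisation of the secondary allylic alcohol.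

Step 17
Reactants: 21 (3aS,4R,6R,10R,11aS)-3-[(dimethylamino)methyl]-6,9-dihydroxy-6,10-dimethyl-2-oxo-2,3,3a,4,5,6,9,10,11,11a-decahydrocyclodeca[b]furan-4-yl 2-methylpropanoate
Product: 22 (3aS,4R,6S,10R,11aS)-3-[(dimethylamino)methyl]-6,9-dihydroxy-6,10-dimethyl-2-oxododecahydrocyclodeca[b]furan-4-yl 2-methylpropanoate
Conditions: H2 (1 atm), PtO2, EtOAc, rt
Reagents that add atoms: none
Why: Heterogeneous hydrogenation of the only C=C bond; C2 and C3 become CH2 groups, so no stereocenter is formed, and the masked lactone has no olefin to lose.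

Step 18
Reactants: 22 (3aS,4R,6S,10R,11aS)-3-[(dimethylamino)methyl]-6,9-dihydroxy-6,10-dimethyl-2-oxododecahydrocyclodeca[b]furan-4-yl 2-methylpropanoate
Product: 23 (3aS,4R,6S,10R,11aS)-3-[(dimethylamino)methyl]-6-hydroxy-6,10-dimethyl-2,9-dioxododecahydrocyclodeca[b]furan-4-yl 2-methylpropanoate
Conditions: (n-Pr)4N[RuO4] (5 mol %), N-methylmorpholine N-oxide, 4 Å molecular sieves, CH2Cl2, rt
Reagents that add atoms: none
Why: Ley–Griffith oxidation of the only secondary alcohol gives the C1 ketone from both epimers; the tertiary C4 hydroxyl cannot be oxidised and the neutral medium should not epimerise C10.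

Step 19
Reactants: 23 (3aS,4R,6S,10R,11aS)-3-[(dimethylamino)methyl]-6-hydroxy-6,10-dimethyl-2,9-dioxododecahydrocyclodeca[b]furan-4-yl 2-methylpropanoate
Product: 25 (3aS,4R,6S,10R,11aS)-6-hydroxy-6,10-dimethyl-3-methylidene-2,9-dioxododecahydrocyclodeca[b]furan-4-yl 2-methylpropanoate (CNP0293926.1), via trimethylammonium iodide 24 (not isolated)
Conditions: MeI (excess), MeOH, rt; then aq. NaHCO3, EtOAc, rt
Reagents that add atoms: none
Why: N-Quaternisation followed by E1cB elimination of trimethylamine from the β-ammonio lactone regenerates the α-methylene lactone; the only β-hydrogen is on C11, so only the exocyclic olefin can form, and bicarbonate is too mild to epimerise C10.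

**Compound list**

1 | (S)-5-[(trityloxy)methyl]dihydrofuran-2(3H)-one | O=C1CC[C@@H](COC(c2ccccc2)(c2ccccc2)c2ccccc2)O1 | starting material
2 | (3R,5S)-3-methyl-5-[(trityloxy)methyl]dihydrofuran-2(3H)-one | O=C1[C@H](C)C[C@@H](COC(c2ccccc2)(c2ccccc2)c2ccccc2)O1 | intermediate
3 | (3R,5S)-3-methyl-5-[(trityloxy)methyl]tetrahydrofuran-2-ol (as its aluminium lactolate, not isolated) | OC1[C@H](C)C[C@@H](COC(c2ccccc2)(c2ccccc2)c2ccccc2)O1 | intermediate
4 | (4R,6S)-4-methyl-7-(trityloxy)hept-1-ene-3,6-diol (C3 epimers) | C=CC(O)[C@H](C)C[C@H](O)COC(c1ccccc1)(c1ccccc1)c1ccccc1 | intermediate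
5 | (4R,6S)-3,6-bis[(4-methoxybenzyl)oxy]-4-methyl-7-(trityloxy)hept-1-ene | C=CC(OCc1ccc(OC)cc1)[C@H](C)C[C@H](OCc1ccc(OC)cc1)COC(c1ccccc1)(c1ccccc1)c1ccccc1 | intermediate
6 | (2S,4R)-2,5-bis[(4-methoxybenzyl)oxy]-4-methylhept-6-en-1-ol | C=CC(OCc1ccc(OC)cc1)[C@H](C)C[C@H](OCc1ccc(OC)cc1)CO | intermediate
7 | (2S,4R)-2,5-bis[(4-methoxybenzyl)oxy]-4-methylhept-6-enal | C=CC(OCc1ccc(OC)cc1)[C@H](C)C[C@H](OCc1ccc(OC)cc1)C=O | intermediate
8 | methyl acrylate | C=CC(=O)OC | starting material
9 | methyl (4S,6R)-3-hydroxy-4,7-bis[(4-methoxybenzyl)oxy]-6-methyl-2-methylidenenon-8-enoate | C=CC(OCc1ccc(OC)cc1)[C@H](C)C[C@H](OCc1ccc(OC)cc1)C(O)C(=C)C(=O)OC | intermediate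
10 | methyl (2Z,4S,6R)-2-(bromomethyl)-4,7-bis[(4-methoxybenzyl)oxy]-6-methylnona-2,8-dienoate | C=CC(OCc1ccc(OC)cc1)[C@H](C)C[C@H](OCc1ccc(OC)cc1)/C=C(\CBr)C(=O)OC | intermediate
11 | (R)-(−)-linalool | C=C[C@](C)(O)CCC=C(C)C | starting material
12 | (R)-triethyl[(3,7-dimethylocta-1,6-dien-3-yl)oxy]silane | C=C[C@](C)(O[Si](CC)(CC)CC)CCC=C(C)C | intermediate
13 | (R)-4-methyl-4-[(triethylsilyl)oxy]hex-5-enal | C=C[C@](C)(O[Si](CC)(CC)CC)CCC=O | intermediate
14 | triethyl{[(3R)-3-methyl-6-[(trimethylsilyl)oxy]hexa-1,5-dien-3-yl]oxy}silane (E/Z mixture) | C=C[C@](C)(O[Si](CC)(CC)CC)CC=CO[Si](C)(C)C | intermediate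
15 | (R)-3-methyl-3-[(triethylsilyl)oxy]pent-4-enal | C=C[C@](C)(O[Si](CC)(CC)CC)CC=O | intermediate
16 | methyl 2-[(3R,5R,6R,7S,9R)-5-hydroxy-7,10-bis[(4-methoxybenzyl)oxy]-3,9-dimethyl-3-[(triethylsilyl)oxy]dodeca-1,11-dien-6-yl]prop-2-enoate | C=CC(OCc1ccc(OC)cc1)[C@H](C)C[C@H](OCc1ccc(OC)cc1)[C@H](C(=C)C(=O)OC)[C@H](O)C[C@@](C)(O[Si](CC)(CC)CC)C=C | intermediate
17 | methyl 2-[(3R,5R,6S,7S,9R)-7,10-bis[(4-methoxybenzyl)oxy]-3,9-dimethyl-5-[(2-methylpropanoyl)oxy]-3-[(triethylsilyl)oxy]dodeca-1,11-dien-6-yl]prop-2-enoate | C=CC(OCc1ccc(OC)cc1)[C@H](C)C[C@H](OCc1ccc(OC)cc1)[C@H](C(=C)C(=O)OC)[C@H](OC(=O)C(C)C)C[C@@](C)(O[Si](CC)(CC)CC)C=C | intermediate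
18 | methyl 2-[(3R,5R,6S,7S,9R)-7,10-dihydroxy-3,9-dimethyl-5-[(2-methylpropanoyl)oxy]-3-[(triethylsilyl)oxy]dodeca-1,11-dien-6-yl]prop-2-enoate (not isolated) | C=CC(O)[C@H](C)C[C@H](O)[C@H](C(=C)C(=O)OC)[C@H](OC(=O)C(C)C)C[C@@](C)(O[Si](CC)(CC)CC)C=C | intermediate
19 | (1R,3R)-3-hydroxy-1-[(2S,3S)-2-[(2R)-3-hydroxy-2-methylpent-4-en-1-yl]-4-methylidene-5-oxooxolan-3-yl]-3-methylpent-4-en-1-yl 2-methylpropanoate | C=C1C(=O)O[C@@H](C[C@@H](C)C(O)C=C)[C@H]1[C@H](OC(=O)C(C)C)C[C@@](C)(O)C=C | intermediate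
20 | (1R,3R)-1-[(2S,3S)-4-[(dimethylamino)methyl]-2-[(2R)-3-hydroxy-2-methylpent-4-en-1-yl]-5-oxooxolan-3-yl]-3-hydroxy-3-methylpent-4-en-1-yl 2-methylpropanoate | CN(C)CC1C(=O)O[C@@H](C[C@@H](C)C(O)C=C)[C@H]1[C@H](OC(=O)C(C)C)C[C@@](C)(O)C=C | intermediate
21 | (3aS,4R,6R,10R,11aS)-3-[(dimethylamino)methyl]-6,9-dihydroxy-6,10-dimethyl-2-oxo-2,3,3a,4,5,6,9,10,11,11a-decahydrocyclodeca[b]furan-4-yl 2-methylpropanoate | CN(C)CC1C(=O)O[C@H]2C[C@@H](C)C(O)C=C[C@](C)(O)C[C@@H](OC(=O)C(C)C)[C@@H]12 | intermediate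
22 | (3aS,4R,6S,10R,11aS)-3-[(dimethylamino)methyl]-6,9-dihydroxy-6,10-dimethyl-2-oxododecahydrocyclodeca[b]furan-4-yl 2-methylpropanoate | CN(C)CC1C(=O)O[C@H]2C[C@@H](C)C(O)CC[C@](C)(O)C[C@@H](OC(=O)C(C)C)[C@@H]12 | intermediate
23 | (3aS,4R,6S,10R,11aS)-3-[(dimethylamino)methyl]-6-hydroxy-6,10-dimethyl-2,9-dioxododecahydrocyclodeca[b]furan-4-yl 2-methylpropanoate | CN(C)CC1C(=O)O[C@H]2C[C@@H](C)C(=O)CC[C@](C)(O)C[C@@H](OC(=O)C(C)C)[C@@H]12 | intermediate
24 | {(3aS,4R,6S,10R,11aS)-6-hydroxy-6,10-dimethyl-4-[(2-methylpropanoyl)oxy]-2,9-dioxododecahydrocyclodeca[b]furan-3-yl}-N,N,N-trimethylmethanaminium iodide (not isolated) | C[N+](C)(C)CC1C(=O)O[C@H]2C[C@@H](C)C(=O)CC[C@](C)(O)C[C@@H](OC(=O)C(C)C)[C@@H]12.[I-] | intermediate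
25 | (3aS,4R,6S,10R,11aS)-6-hydroxy-6,10-dimethyl-3-methylidene-2,9-dioxododecahydrocyclodeca[b]furan-4-yl 2-methylpropanoate (CNP0293926.1) | C=C1C(=O)O[C@H]2C[C@@H](C)C(=O)CC[C@](C)(O)C[C@@H](OC(=O)C(C)C)[C@@H]12 | target

**Step count and risks**

Total step count: 19. Longest linear sequence: 15 steps (steps 1–7, then 12–19).

Steps most likely to fail:

Step 16 (ring closure). The cyclisation may lose to intermolecular metathesis, may stall at the alkylidene of the hindered C4 vinyl group, and ruthenium hydrides may isomerise the C1 allylic alcohol. The fallback changes the oxidation level of the ring-closing partner. Setting out from 20, MnO2 in CH2Cl2 would oxidise the secondary allylic alcohol to the vinyl ketone (1R,3R)-1-[(2S,3S)-4-[(dimethylamino)methyl]-2-[(2R)-2-methyl-3-oxopent-4-en-1-yl]-5-oxooxolan-3-yl]-3-hydroxy-3-methylpent-4-en-1-yl 2-methylpropanoate F1. Enone–olefin ring-closing metathesis (second-generation Hoveyda–Grubbs catalyst [RuCl2(=CH-C6H4-2-O-i-Pr)(H2IMes)], CSA, toluene, 80 °C, 1 mM) would then form the same C2=C3 bond and give the cyclic γ-hydroxy enone (3aS,4R,6R,10R,11aS)-3-[(dimethylamino)methyl]-6-hydroxy-6,10-dimethyl-2,9-dioxo-2,3,3a,4,5,6,9,10,11,11a-decahydrocyclodeca[b]furan-4-yl 2-methylpropanoate F2. The catalyst should load only on the C4 vinyl group, no allylic alcohol is left to isomerise, and the Z enone can rest as its transannular hemiketal. Hydrogenation of F2 (H2, PtO2, EtOAc) comes back to the route at 23 and makes step 18 unnecessary.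

Step 12 (fragment union). Transfer of chirality from C8 to C7 and C6 may be poor: the aldehyde may add to the wrong face of C7 if the C8 ether oxygen does not hold indium, and the syn C6/C7 ratio may erode with this α-unbranched aldehyde. The fallback replaces chelate control by catalyst control. Setting out from 10 and 15, a chromium-catalysed Nozaki–Hiyama–Kishi-type allylation (CrCl2 10 mol %, chiral oxazoline–sulfonamide ligand, Mn powder, Me3SiCl, Et3N, THF, rt) should give the silyl ether methyl 2-[(3R,5R,6S,7S,9R)-7,10-bis[(4-methoxybenzyl)oxy]-3,9-dimethyl-3-[(triethylsilyl)oxy]-5-[(trimethylsilyl)oxy]dodeca-1,11-dien-6-yl]prop-2-enoate F3, with the ligand and not the C8 ether deciding the face of addition. Mild acidic work-up (citric acid, MeOH) would cleave the O–SiMe3 bond and come back to the route at 16.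

Step 17 (olefin reduction). Reduction of the hindered ring olefin may be slow and may be accompanied by hydrogenolysis of the allylic C–O bonds at C1 or C4. The fallback is an internal redox instead of H2. Setting out from 21 (as its camphorsulfonate salt), a cationic rhodium bisphosphine catalyst ([Rh(cod)(dppe)]BF4, pre-activated with H2, THF, 60 °C) should isomerise the secondary allylic alcohol through its enol directly to the saturated ketone; the tertiary C4 carbinol cannot isomerise. This comes back to the route at 23, makes step 18 unnecessary and forms no compound outside the list (F0).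

Further compounds
F1 | step 16 | (1R,3R)-1-[(2S,3S)-4-[(dimethylamino)methyl]-2-[(2R)-2-methyl-3-oxopent-4-en-1-yl]-5-oxooxolan-3-yl]-3-hydroxy-3-methylpent-4-en-1-yl 2-methylpropanoate | CN(C)CC1C(=O)O[C@@H](C[C@@H](C)C(=O)C=C)[C@H]1[C@H](OC(=O)C(C)C)C[C@@](C)(O)C=C
F2 | step 16 | (3aS,4R,6R,10R,11aS)-3-[(dimethylamino)methyl]-6-hydroxy-6,10-dimethyl-2,9-dioxo-2,3,3a,4,5,6,9,10,11,11a-decahydrocyclodeca[b]furan-4-yl 2-methylpropanoate | CN(C)CC1C(=O)O[C@H]2C[C@@H](C)C(=O)C=C[C@](C)(O)C[C@@H](OC(=O)C(C)C)[C@@H]12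
F3 | step 12 | methyl 2-[(3R,5R,6S,7S,9R)-7,10-bis[(4-methoxybenzyl)oxy]-3,9-dimethyl-3-[(triethylsilyl)oxy]-5-[(trimethylsilyl)oxy]dodeca-1,11-dien-6-yl]prop-2-enoate | C=CC(OCc1ccc(OC)cc1)[C@H](C)C[C@H](OCc1ccc(OC)cc1)[C@H](C(=C)C(=O)OC)[C@H](O[Si](C)(C)C)C[C@@](C)(O[Si](CC)(CC)CC)C=C
F0 | step 17 | none | none
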